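**Plan**

1. Retrosynthesis: the pyridone is contracted rather than opened. Its C4–C5 bond is exchanged for a C4–C6 bond, which turns the 5-aryl-4-hydroxy-2-pyridone into a 3-acyl-5-(4-hydroxybenzyl)tetramic acid built from L-tyrosine.
2. Further cuts: ring bond C3–C4 (Dieckmann), amide bond N1–C2 (acylketene aminolysis), the bond from C3 to the side-chain carbonyl (C-acylation of Meldrum's acid), and the sp3–sp2 bond C5'–C6' of the side chain (Negishi coupling).
3. Forward order: the C1'–C5' unit comes from a meso 2,4-dimethylpentane-1,5-diol, the butenyl end is coupled on, and the alcohol is oxidised to the acid. The acid is extended by Meldrum's acid and joined to tyrosine methyl ester, the pyrrolidine-2,4-dione ring is closed, and only then is it expanded to the pyridone. The phenol ring is bought inside tyrosine.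
4. Enabling feature: N1, C2, C3, C4 and C6 of the pyridone are the five ring atoms of a tyrosine-derived tetramic acid (C6 = tyrosine α-carbon, C4 = tyrosine carboxyl carbon). The aryl-bearing C5 is the tyrosine benzylic carbon, one bond outside that five-membered ring, and a 1,2-shift can slide it in.
5. Stereochemistry: the syn relation of the two methyl-bearing carbons comes from the cis anhydride and their absolute sense from lipase desymmetrisation of the meso diol. The E alkene comes from (E)-2-bromobut-2-ene with retention. The tyrosine stereocentre is temporary and vanishes in the ring expansion.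

Key step: step 10

Assumption: the Pseudomonas fluorescens lipase is taken to acetylate the meso diol in the sense that gives the (2R,4S)-monoacetate, and an Aspergillus oryzae strain expressing the ring-expanding cytochrome P450 ApdE of the aspyridone pathway (native acyl chain also 2,4-dimethyl-branched) is taken to be obtainable by standard transformation.

**Route**

Step 1
Reactants: 1 cis-2,4-dimethylglutaric anhydride (meso, (3R,5S)-3,5-dimethyloxane-2,6-dione)
Product: 2 meso-(2R,4S)-2,4-dimethylpentane-1,5-diol
Conditions: LiAlH4, THF, 0 °C to reflux; then H2O, aq NaOH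
Reagents that add atoms: none
Why: Hydride reduction of a cyclic anhydride by LiAlH4 delivers both carbonyl carbons as primary alcohols without enolising the two α-carbons, so the cis (meso) relation fixed in the ring is carried into the open-chain diol.

Step 2
Reactants: 2 meso-(2R,4S)-2,4-dimethylpentane-1,5-diol
Product: 3 (2S,4R)-5-hydroxy-2,4-dimethylpentyl acetate (the same compound as (2R,4S)-5-acetoxy-2,4-dimethylpentan-1-ol)
Conditions: Pseudomonas fluorescens lipase (Amano AK), vinyl acetate, THF, rt; stopped when 2 is consumed
Reagents that add atoms: vinyl acetate, C=COC(C)=O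
Why: Lipase-catalysed irreversible transesterification (enantiotopic-group-selective acylation of a meso diol) should acetylate only one of the two mirror-related hydroxymethyl arms, so that no new stereocentre is made but the chiral active site fixes the absolute configuration of both methyl-bearing carbons at once, while loss of the enol as acetaldehyde keeps the acyl transfer from reversing.

Step 3
Reactants: 3 (2S,4R)-5-hydroxy-2,4-dimethylpentyl acetate
Product: 4 (2S,4R)-5-iodo-2,4-dimethylpentyl acetate
Conditions: I2, PPh3, imidazole, CH2Cl2, 0 °C to rt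
Reagents that add atoms: iodine, II
Why: Appel-type iodination under Garegg–Samuelsson conditions converts the primary alcohol through its alkoxyphosphonium salt into the iodide by SN2 displacement at CH2, which leaves the neighbouring stereocentre and the acetate untouched.

Step 4
Reactants: 4 (2S,4R)-5-iodo-2,4-dimethylpentyl acetate; 5 (E)-2-bromobut-2-ene
Product: 7 (2S,4R,6E)-2,4,6-trimethyloct-6-en-1-yl acetate, via alkylzinc iodide 6 (not isolated)
Conditions: Zn dust (activated with BrCH2CH2Br and Me3SiCl), LiCl, THF, 40 °C; then 5, Pd(OAc)2 (2 mol %), SPhos (4 mol %), THF, rt to 40 °C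
Reagents that add atoms: zinc, [Zn] (its atom is held only in 6 and is absent from 7)
Why: Negishi cross-coupling, in which LiCl-assisted insertion of zinc into the primary C–I bond gives an acetate-tolerant alkylzinc that transmetalates to the alkenylpalladium bromide formed from 5 and zerovalent palladium with retention of the E geometry, the bulky electron-rich biarylphosphine making reductive elimination faster than β-hydride elimination.

Step 5
Reactants: 7 (2S,4R,6E)-2,4,6-trimethyloct-6-en-1-yl acetate
Product: 8 (2S,4R,6E)-2,4,6-trimethyloct-6-en-1-ol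
Conditions: K2CO3 (cat.), MeOH, rt
Reagents that add atoms: none
Why: Carbonate-catalysed transesterification with methanol (Zemplén-type deacetylation) frees the primary alcohol under conditions that cannot reach the non-acidic methyl stereocentres or the alkene.

Step 6
Reactants: 8 (2S,4R,6E)-2,4,6-trimethyloct-6-en-1-ol
Product: 10 (2S,4R,6E)-2,4,6-trimethyloct-6-enoic acid, via aldehyde 9 (not isolated)
Conditions: TEMPO (cat.), PhI(OAc)2 (2.2 equiv), MeCN/H2O, 0 °C to rt
Reagents that add atoms: water, O
Why: Oxoammonium-mediated oxidation (TEMPO with PhI(OAc)2 in aqueous acetonitrile) takes the primary alcohol through aldehyde 9 to the acid, water supplying the second oxygen, under near-neutral conditions that should neither enolise the α-methyl stereocentre nor attack the trisubstituted alkene.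

Step 7
Reactants: 10 (2S,4R,6E)-2,4,6-trimethyloct-6-enoic acid; 11 Meldrum's acid (2,2-dimethyl-1,3-dioxane-4,6-dione)
Product: 12 5-[(2S,4R,6E)-1-hydroxy-2,4,6-trimethyloct-6-en-1-ylidene]-2,2-dimethyl-1,3-dioxane-4,6-dione (acyl Meldrum's acid, enol form)
Conditions: DCC, DMAP, CH2Cl2, 0 °C to rt; filtration, wash with cold aq KHSO4; used crude
Reagents that add atoms: none
Why: Steglich-type carbodiimide and DMAP activation of the acid followed by C-acylation of the Meldrum's acid anion gives the enolised acyl derivative, whose enol double bond lies between the former carboxyl carbon and the dioxanedione ring and so does not involve the adjacent methyl stereocentre.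

Step 8
Reactants: 12 acyl Meldrum's acid of the chain acid; 13 L-tyrosine methyl ester (free base, methyl (2S)-2-amino-3-(4-hydroxyphenyl)propanoate)
Product: 15 methyl N-[(4S,6R,8E)-4,6,8-trimethyl-3-oxodec-8-enoyl]-L-tyrosinate, via acylketene 14 (not isolated)
Conditions: MeCN, 80 °C
Reagents that add atoms: none
Why: Thermal retro-hetero-Diels–Alder fragmentation of the acyl Meldrum's acid expels acetone and CO2 to give acylketene 14, which is captured by the most nucleophilic site present, the primary amine of 13, in an acylketene aminolysis that leaves the slower phenol and the stereocentres alone.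

Step 9
Reactants: 15 methyl N-[(4S,6R,8E)-4,6,8-trimethyl-3-oxodec-8-enoyl]-L-tyrosinate
Product: 16 (5S)-4-hydroxy-5-(4-hydroxybenzyl)-3-[(2S,4R,6E)-2,4,6-trimethyloct-6-enoyl]-1,5-dihydro-2H-pyrrol-2-one (3-acyltetramic acid)
Conditions: NaOMe (2.5 equiv), MeOH, rt, 30 min; then aq HCl to pH 2
Reagents that add atoms: none
Why: Lacey–Dieckmann cyclisation, in which the β-ketoamide enolate attacks the methyl ester in a 5-exo-trig acyl substitution to close the pyrrolidine-2,4-dione, should spare the acyl α-stereocentre because the negative charge sits on the doubly stabilised enolate and then on the tetramate, and any epimerisation of the ring carbon from tyrosine costs only material since that centre is erased in step 10.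

Step 10
Reactants: 16 (5S)-3-acyl-5-(4-hydroxybenzyl)tetramic acid
Product: 17 4-hydroxy-5-(4-hydroxyphenyl)-3-[(2S,4R,6E)-2,4,6-trimethyloct-6-enoyl]pyridin-2(1H)-one
Conditions: Aspergillus oryzae whole cells expressing the ring-expanding cytochrome P450 ApdE with the host NADPH-cytochrome P450 reductase (no other tailoring oxidase of the cluster), 16 fed in DMSO, aerated culture, 28 °C; EtOAc extraction at pH 3
Reagents that add atoms: none
Why: The high-valent iron-oxo species of the P450 should abstract a hydrogen atom from the benzylic CH2 of the 4-hydroxybenzyl group, the benzylic radical should add to the neighbouring ring carbon C4, and the cyclopropyloxy radical so formed should break the old C4–C5 bond, which moves the benzylic carbon into the ring and leaves the radical next to nitrogen, where a second one-electron oxidation and loss of a proton aromatise the ring. The closest known reaction type is the Dowd–Beckwith radical ring expansion, known in enzymatic form as the P450-catalysed tetramic acid to 2-pyridone ring expansion of fungal pyridone biosynthesis on this same 3-acyl-5-(4-hydroxybenzyl)tetramate class. The six-membered ring therefore arises by one-carbon ring expansion of the five-membered lactam (transient 3-exo-trig closure, then β-scission), not by cyclisation of an open chain. No new stereocentre is formed, the tyrosine-derived ring stereocentre is consumed and the two chain stereocentres lie far from the reacting atoms. The step needs hydrogen abstraction at the benzylic position rather than at the allylic C–H bonds or the alkene of the chain, and rearrangement rather than oxygen rebound to the benzylic alcohol. Both are secured by the unchanged native head group, whose binding holds the benzylic C–H over the iron and the radical beside C4, and the direction of the shift places the aryl group on C5 and leaves C6 as CH.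

**Compound list**

1 | cis-2,4-dimethylglutaric anhydride (meso) | O=C1[C@H](C)C[C@H](C)C(=O)O1 | starting material
2 | meso-(2R,4S)-2,4-dimethylpentane-1,5-diol | OC[C@H](C)C[C@H](C)CO | intermediate
3 | (2S,4R)-5-hydroxy-2,4-dimethylpentyl acetate | OC[C@H](C)C[C@H](C)COC(C)=O | intermediate
4 | (2S,4R)-5-iodo-2,4-dimethylpentyl acetate | IC[C@H](C)C[C@H](C)COC(C)=O | intermediate
5 | (E)-2-bromobut-2-ene | C/C=C(\C)Br | starting material
6 | [(2R,4S)-5-acetoxy-2,4-dimethylpentyl]zinc iodide | I[Zn]C[C@H](C)C[C@H](C)COC(C)=O | intermediate (not isolated)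
7 | (2S,4R,6E)-2,4,6-trimethyloct-6-en-1-yl acetate | C/C=C(\C)C[C@H](C)C[C@H](C)COC(C)=O | intermediate
8 | (2S,4R,6E)-2,4,6-trimethyloct-6-en-1-ol | C/C=C(\C)C[C@H](C)C[C@H](C)CO | intermediate
9 | (2S,4R,6E)-2,4,6-trimethyloct-6-enal | C/C=C(\C)C[C@H](C)C[C@H](C)C=O | intermediate (not isolated)
10 | (2S,4R,6E)-2,4,6-trimethyloct-6-enoic acid | C/C=C(\C)C[C@H](C)C[C@H](C)C(=O)O | intermediate
11 | Meldrum's acid | CC1(C)OC(=O)CC(=O)O1 | starting material
12 | 5-[(2S,4R,6E)-1-hydroxy-2,4,6-trimethyloct-6-en-1-ylidene]-2,2-dimethyl-1,3-dioxane-4,6-dione | C/C=C(\C)C[C@H](C)C[C@H](C)C(O)=C1C(=O)OC(C)(C)OC1=O | intermediate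
13 | L-tyrosine methyl ester | COC(=O)[C@@H](N)Cc1ccc(O)cc1 | starting material
14 | (4S,6R,8E)-4,6,8-trimethyldeca-1,8-diene-1,3-dione (acylketene) | C/C=C(\C)C[C@H](C)C[C@H](C)C(=O)C=C=O | intermediate (not isolated)
15 | methyl N-[(4S,6R,8E)-4,6,8-trimethyl-3-oxodec-8-enoyl]-L-tyrosinate | C/C=C(\C)C[C@H](C)C[C@H](C)C(=O)CC(=O)N[C@@H](Cc1ccc(O)cc1)C(=O)OC | intermediate
16 | (5S)-4-hydroxy-5-(4-hydroxybenzyl)-3-[(2S,4R,6E)-2,4,6-trimethyloct-6-enoyl]-1,5-dihydro-2H-pyrrol-2-one | C/C=C(\C)C[C@H](C)C[C@H](C)C(=O)C1=C(O)[C@H](Cc2ccc(O)cc2)NC1=O | intermediate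
17 | 4-hydroxy-5-(4-hydroxyphenyl)-3-[(2S,4R,6E)-2,4,6-trimethyloct-6-enoyl]pyridin-2(1H)-one | C/C=C(\C)C[C@H](C)C[C@H](C)C(=O)c1c(O)c(-c2ccc(O)cc2)c[nH]c1=O | target

**Count**

Total step count: 10. Longest linear sequence: 10 steps (1 to 17); 5, 11 and 13 are bought and enter directly.

**Steps most likely to fail**

1. Step 10. What may go wrong: oxygen rebound onto the benzylic radical instead of rearrangement (hydroxylation shunt), hydrogen abstraction or epoxidation on the unnatural alkene-bearing chain, or poor uptake and turnover of the fed substrate by the cells.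

   Fallback, setting out from acyl Meldrum's acid 12 and returning at 17, by purely chemical ring construction:
   - Commercial methyl 2-(4-hydroxyphenyl)acetate would be silylated (TBSCl, imidazole, DMF) to methyl 2-[4-(tert-butyldimethylsilyloxy)phenyl]acetate F1.
   - F1 would be aminomethylenated with tert-butoxybis(dimethylamino)methane (toluene, 80 °C) to methyl (2E)-2-[4-(tert-butyldimethylsilyloxy)phenyl]-3-(dimethylamino)prop-2-enoate F2.
   - Amine exchange with NH4OAc in MeOH would give the primary enamino ester methyl (2Z)-3-amino-2-[4-(tert-butyldimethylsilyloxy)phenyl]prop-2-enoate F3.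
   - Heating F3 with 12 in toluene should give, through acylketene 14, the N-acyl enamino ester methyl (2Z)-2-[4-(tert-butyldimethylsilyloxy)phenyl]-3-{[(4S,6R,8E)-4,6,8-trimethyl-3-oxodec-8-enoyl]amino}prop-2-enoate F4. The silyl ether keeps the phenol from competing with the weakly nucleophilic enamine nitrogen.
   - NaOMe in MeOH should first strip the aryl silyl ether to the phenol methyl (2Z)-2-(4-hydroxyphenyl)-3-{[(4S,6R,8E)-4,6,8-trimethyl-3-oxodec-8-enoyl]amino}prop-2-enoate F5 (not isolated). It should then close the pyridone by a 6-exo-trig Dieckmann condensation of the β-ketoamide carbon onto the acrylate ester, giving 17 on acidification.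

   This enamino ester acylation and Dieckmann sequence is an established route to 3-substituted 4-hydroxy-2-pyridones. It puts the aryl group on C5 because that carbon was the α-carbon of the arylacetate.

2. Step 4. What may go wrong: sluggish or incomplete zinc insertion at the β-branched primary iodide, and loss of the alkylzinc by protonation or homocoupling before it transmetalates.

   Fallback, setting out from iodide 4 and returning at acetate 7, with boron in place of zinc:
   - Copper-catalysed borylation (B2pin2, CuI, PPh3, LiOt-Bu, DMF, rt; tert-butoxide chosen to spare the acetate) would give (2S,4S)-2,4-dimethyl-5-(4,4,5,5-tetramethyl-1,3,2-dioxaborolan-2-yl)pentyl acetate F6.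
   - Aqueous KHF2 in MeOH would convert F6 into the storable salt potassium [(2S,4S)-5-acetoxy-2,4-dimethylpentyl]trifluoroborate F7.
   - Suzuki–Miyaura coupling of F7 with 5 (PdCl2(dppf), Cs2CO3, toluene/H2O, 80 °C) should give 7. Any acetate lost under the hot carbonate only anticipates step 5.

   The descriptor at the boron-bearing end reads S only because CH2B ranks below the chain CH2. No bond at a stereocentre is touched.

3. Step 2. What may go wrong: insufficient discrimination between the two enantiotopic hydroxymethyl groups, or overrun to the diacetate, which erodes an enantiomeric purity that no later step can restore.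

   Fallback, setting out from anhydride 1 and returning at alcohol 8, by desymmetrising the anhydride instead of the diol:
   - Cinchona alkaloid-mediated methanolysis (quinidine or quinine, whichever pseudoenantiomer gives the required sense, MeOH, toluene, −55 °C) would give the half-ester (2R,4S)-5-methoxy-2,4-dimethyl-5-oxopentanoic acid F8.
   - Chemoselective reduction of the free acid with BH3·SMe2 (THF, 0 °C) would give methyl (2S,4R)-5-hydroxy-2,4-dimethylpentanoate F9, used at once to forestall lactonisation.
   - Appel iodination (I2, PPh3, imidazole) would give methyl (2S,4R)-5-iodo-2,4-dimethylpentanoate F10.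
   - Zinc insertion as in step 4 would give [(2R,4S)-5-methoxy-2,4-dimethyl-5-oxopentyl]zinc iodide F11 (not isolated), and Negishi coupling with 5 would give methyl (2S,4R,6E)-2,4,6-trimethyloct-6-enoate F12.
   - LiAlH4 (THF, 0 °C) would reduce F12 to 8 without exposing the α-stereocentre to base.

Further compounds
F1 | step 10 | methyl 2-[4-(tert-butyldimethylsilyloxy)phenyl]acetate | COC(=O)Cc1ccc(O[Si](C)(C)C(C)(C)C)cc1
F2 | step 10 | methyl (2E)-2-[4-(tert-butyldimethylsilyloxy)phenyl]-3-(dimethylamino)prop-2-enoate | CN(C)/C=C(\c1ccc(O[Si](C)(C)C(C)(C)C)cc1)C(=O)OC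
F3 | step 10 | methyl (2Z)-3-amino-2-[4-(tert-butyldimethylsilyloxy)phenyl]prop-2-enoate | N/C=C(/c1ccc(O[Si](C)(C)C(C)(C)C)cc1)C(=O)OC
F4 | step 10 | methyl (2Z)-2-[4-(tert-butyldimethylsilyloxy)phenyl]-3-{[(4S,6R,8E)-4,6,8-trimethyl-3-oxodec-8-enoyl]amino}prop-2-enoate | C/C=C(\C)C[C@H](C)C[C@H](C)C(=O)CC(=O)N/C=C(/c1ccc(O[Si](C)(C)C(C)(C)C)cc1)C(=O)OC
F5 | step 10 | methyl (2Z)-2-(4-hydroxyphenyl)-3-{[(4S,6R,8E)-4,6,8-trimethyl-3-oxodec-8-enoyl]amino}prop-2-enoate | C/C=C(\C)C[C@H](C)C[C@H](C)C(=O)CC(=O)N/C=C(/c1ccc(O)cc1)C(=O)OC
F6 | step 4 | (2S,4S)-2,4-dimethyl-5-(4,4,5,5-tetramethyl-1,3,2-dioxaborolan-2-yl)pentyl acetate | CC1(C)OB(C[C@H](C)C[C@H](C)COC(C)=O)OC1(C)C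
F7 | step 4 | potassium [(2S,4S)-5-acetoxy-2,4-dimethylpentyl]trifluoroborate | [K+].F[B-](F)(F)C[C@H](C)C[C@H](C)COC(C)=O
F8 | step 2 | (2R,4S)-5-methoxy-2,4-dimethyl-5-oxopentanoic acid | OC(=O)[C@H](C)C[C@H](C)C(=O)OC
F9 | step 2 | methyl (2S,4R)-5-hydroxy-2,4-dimethylpentanoate | OC[C@H](C)C[C@H](C)C(=O)OC
F10 | step 2 | methyl (2S,4R)-5-iodo-2,4-dimethylpentanoate | IC[C@H](C)C[C@H](C)C(=O)OC
F11 | step 2 | [(2R,4S)-5-methoxy-2,4-dimethyl-5-oxopentyl]zinc iodide | I[Zn]C[C@H](C)C[C@H](C)C(=O)OC
F12 | step 2 | methyl (2S,4R,6E)-2,4,6-trimethyloct-6-enoate | C/C=C(\C)C[C@H](C)C[C@H](C)C(=O)OC
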